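**Retrosynthetic overview**
1. Target 26 ⇐ oxidative demethylation of 2H-chromen-8-ol 24 ⇐ ring expansion of spirodienone 23, in which the five-membered ring O1–C2–C3=C4–C8a becomes the six-membered pyran by a 1,2-shift of C4 from C8a to C4a ⇐ dearomatising spiroetherification of (Z)-hydroxystyryl carbinol 22.
2. Enabling feature: in 23 the spiro carbon (future C8a) carries both the ring oxygen O1 and the vinylic carbon C4. It adjoins the only hydrogen-bearing terminus (future C4a) of the dienone in the six-membered carbocycle. O1 and the neighbouring methoxy group stabilise the cation left behind, and rearomatisation drives the shift. The C2–O1 bond is never broken, so C2 keeps its configuration, whereas closure through an ortho-quinone methide would erase it.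
3. 22 ⇐ Sonogashira coupling and cis-semihydrogenation of aryl iodide 19 (from 3,4-dimethoxyphenol) with (S)-propargylic alcohol 16 ⇐ Sharpless epoxidation and epoxy chloride fragmentation of (Z)-allylic alcohol 12 ⇐ B-alkyl Suzuki coupling of vinylcyclohexene 7 with iodide 10.
4. 7 ⇐ McMurry ring closure ⇐ selective ozonolysis and methyl ketone formation ⇐ enantioselective boron Ireland–Claisen rearrangement of geranyl propionate 1, which sets both ring stereocentres.
5. Order of ring formation: cyclohexene (step 4), spiro-dihydrofuran (step 15), pyran by expansion with rearomatisation of the carbocycle (step 16), quinone (step 17).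

Key step: step 16

Assumption: in step 1 the enolate geometry (methyl cis to O–B with i-Pr2NEt in CH2Cl2) and the facial sense of the (R,R)-controller are taken by analogy with simple crotyl and geranyl esters; if the sense is the opposite, the equally accessible (S,S)-controller is used in the same way.

**Step 1**
Reactants: 1 geranyl propionate
Product: 3 (2R,3S)-3-ethenyl-2,3,7-trimethyloct-6-enoic acid, via boron ketene acetal 2 (not isolated)
Conditions: (R,R)-N,N'-bis[3,5-bis(trifluoromethyl)benzenesulfonyl]-1,2-diphenylethane-1,2-diamine, BBr3, CH2Cl2, rt, then evacuation; 1, i-Pr2NEt, CH2Cl2, −78 °C → −20 °C; aqueous work-up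
Reagents that add atoms: none
Why: Enantioselective boron-enolate Ireland–Claisen rearrangement: the ketene acetal with methyl cis to O–B and the (E)-alkene should pass through a chair with the enolate methyl and the homoprenyl chain equatorial, which fixes the relative configuration of C2 and C3, while the C2-symmetric diazaborolidine shields one enolate face and fixes the absolute one.

**Step 2**
Reactants: 3 (2R,3S)-3-ethenyl-2,3,7-trimethyloct-6-enoic acid
Product: 4 (3R,4S)-4-ethenyl-3,4,8-trimethylnon-7-en-2-one
Conditions: MeLi (2.2 equiv), Et2O, 0 °C → rt; then H2O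
Reagents that add atoms: methyllithium [Li]C
Why: Organolithium addition to a lithium carboxylate (acid to methyl ketone conversion) is reliable for hindered acids, and the ketone is released only on quench, so over-addition and epimerisation next to the carbonyl group should stay small.

**Step 3**
Reactants: 4 (3R,4S)-4-ethenyl-3,4,8-trimethylnon-7-en-2-one
Product: 6 (4S,5R)-4-ethenyl-4,5-dimethyl-6-oxoheptanal, via secondary ozonide 5 (not isolated)
Conditions: O3 (1 equiv), CH2Cl2, −78 °C; then Me2S, −78 °C → rt
Reagents that add atoms: ozone [O-][O+]=O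
Why: Ozonolysis with reductive work-up: the electron-rich trisubstituted alkene reacts much faster with ozone than the hindered monosubstituted vinyl group, so one equivalent should cleave only the former.

**Step 4**
Reactants: 6 (4S,5R)-4-ethenyl-4,5-dimethyl-6-oxoheptanal
Product: 7 (5S,6S)-5-ethenyl-1,5,6-trimethylcyclohex-1-ene
Conditions: TiCl3(DME)1.5, Zn–Cu couple, DME, reflux, slow addition of 6
Reagents that add atoms: none
Why: Intramolecular McMurry coupling: low-valent titanium joins the ketone and aldehyde carbons and deoxygenates the pinacolate to the trisubstituted ring alkene, a closure well known for 1,6-keto aldehydes, and it touches neither the stereocentres nor the vinyl group.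

**Step 5**
Reactants: 8 but-2-yn-1-ol
Product: 10 (2Z)-3-iodobut-2-en-1-ol, via cyclic alkenylalanate 9 (not isolated)
Conditions: NaAlH2(OCH2CH2OMe)2, Et2O, 0 °C → rt; then N-iodosuccinimide, THF, −78 °C; aqueous work-up
Reagents that add atoms: N-iodosuccinimide O=C1CCC(=O)N1I
Why: Alkoxide-directed trans-hydroalumination of a propargylic alcohol places aluminium on the distal carbon in a five-membered alanate, and iodinolysis with retention gives the (Z)-iodide.

**Step 6**
Reactants: 7 (5S,6S)-5-ethenyl-1,5,6-trimethylcyclohex-1-ene; 10 (2Z)-3-iodobut-2-en-1-ol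
Product: 12 (2Z)-3-methyl-5-[(1S,2R)-1,2,3-trimethylcyclohex-3-en-1-yl]pent-2-en-1-ol, via B-alkyl-9-BBN adduct 11 (not isolated)
Conditions: 9-BBN-H, THF, rt; then 10, PdCl2(dppf), AsPh3, Cs2CO3, DMF–H2O, rt
Reagents that add atoms: none
Why: Hydroboration and B-alkyl Suzuki–Miyaura coupling: 9-BBN-H adds only to the monosubstituted vinyl group in the anti-Markovnikov sense, and the cross-coupling keeps the alkene geometry of 10.

**Step 7**
Reactants: 12 (2Z)-3-methyl-5-[(1S,2R)-1,2,3-trimethylcyclohex-3-en-1-yl]pent-2-en-1-ol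
Product: 13 [(2R,3S)-3-methyl-3-{2-[(1S,2R)-1,2,3-trimethylcyclohex-3-en-1-yl]ethyl}oxiran-2-yl]methanol
Conditions: Ti(O-i-Pr)4 (cat.), D-(−)-diisopropyl tartrate (cat.), t-BuOOH, 4 Å molecular sieves, CH2Cl2, −20 °C
Reagents that add atoms: tert-butyl hydroperoxide CC(C)(C)OO
Why: Sharpless asymmetric epoxidation: with the D-(−)-tartrate, oxygen is delivered to the face of the (Z)-allylic alcohol that makes the fully substituted epoxide carbon (S), which sets the C–O bond that ends as O1–C2 of the target, and the isolated ring alkene is not touched.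

**Step 8**
Reactants: 13 [(2R,3S)-3-methyl-3-{2-[(1S,2R)-1,2,3-trimethylcyclohex-3-en-1-yl]ethyl}oxiran-2-yl]methanol
Product: 14 (2S,3S)-3-(chloromethyl)-2-methyl-2-{2-[(1S,2R)-1,2,3-trimethylcyclohex-3-en-1-yl]ethyl}oxirane
Conditions: PPh3, CCl4, NaHCO3 (cat.), reflux
Reagents that add atoms: tetrachloromethane ClC(Cl)(Cl)Cl
Why: Appel reaction: chloride displaces the activated primary alcohol under neutral conditions that spare the trisubstituted epoxide and both epoxide stereocentres.

**Step 9**
Reactants: 14 (2S,3S)-3-(chloromethyl)-2-methyl-2-{2-[(1S,2R)-1,2,3-trimethylcyclohex-3-en-1-yl]ethyl}oxirane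
Product: 16 (3S)-3-methyl-5-[(1S,2R)-1,2,3-trimethylcyclohex-3-en-1-yl]pent-1-yn-3-ol, via dilithium alkoxide acetylide 15 (not isolated)
Conditions: n-BuLi (3.3 equiv), THF, −40 °C → 0 °C; then H2O
Reagents that add atoms: none
Why: Base-induced double elimination of a 2,3-epoxy chloride (deprotonation next to chlorine, β-opening of the epoxide, dehydrochlorination) gives the terminal propargylic alcohol, and the tertiary C–O bond is never broken, so the configuration is retained.

**Step 10**
Reactants: 17 3,4-dimethoxyphenol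
Product: 18 2-iodo-4,5-dimethoxyphenol
Conditions: N-iodosuccinimide, MeCN, 0 °C
Reagents that add atoms: N-iodosuccinimide O=C1CCC(=O)N1I
Why: Electrophilic aromatic iodination should go to the position ortho to the hydroxyl and para to the 3-methoxy group, the most activated and least hindered site.

**Step 11**
Reactants: 18 2-iodo-4,5-dimethoxyphenol
Product: 19 2-iodo-4,5-dimethoxyphenyl acetate
Conditions: Ac2O, pyridine, 0 °C → rt
Reagents that add atoms: acetic anhydride CC(=O)OC(C)=O
Why: O-Acetylation masks the phenol so that the ortho-alkynyl arene of the next step cannot cyclise to a benzofuran.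

**Step 12**
Reactants: 16 (3S)-3-methyl-5-[(1S,2R)-1,2,3-trimethylcyclohex-3-en-1-yl]pent-1-yn-3-ol; 19 2-iodo-4,5-dimethoxyphenyl acetate
Product: 20 2-{(3S)-3-hydroxy-3-methyl-5-[(1S,2R)-1,2,3-trimethylcyclohex-3-en-1-yl]pent-1-yn-1-yl}-4,5-dimethoxyphenyl acetate
Conditions: PdCl2(PPh3)2 (cat.), CuI (cat.), Et3N, THF, rt
Reagents that add atoms: none
Why: Sonogashira coupling of an aryl iodide with a terminal tertiary propargylic alcohol runs at room temperature and tolerates the free hydroxyl group, the acetate and the ring alkene.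

**Step 13**
Reactants: 20 2-{(3S)-3-hydroxy-3-methyl-5-[(1S,2R)-1,2,3-trimethylcyclohex-3-en-1-yl]pent-1-yn-1-yl}-4,5-dimethoxyphenyl acetate
Product: 21 2-{(1Z,3S)-3-hydroxy-3-methyl-5-[(1S,2R)-1,2,3-trimethylcyclohex-3-en-1-yl]pent-1-en-1-yl}-4,5-dimethoxyphenyl acetate
Conditions: H2 (1 atm), Pd/CaCO3 poisoned with Pb(OAc)2, quinoline, EtOAc, rt
Reagents that add atoms: none
Why: Cis-selective semihydrogenation over poisoned palladium delivers both hydrogens to one face of the alkyne to give the (Z)-alkene and leaves the trisubstituted ring alkene alone.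

**Step 14**
Reactants: 21 2-{(1Z,3S)-3-hydroxy-3-methyl-5-[(1S,2R)-1,2,3-trimethylcyclohex-3-en-1-yl]pent-1-en-1-yl}-4,5-dimethoxyphenyl acetate
Product: 22 2-{(1Z,3S)-3-hydroxy-3-methyl-5-[(1S,2R)-1,2,3-trimethylcyclohex-3-en-1-yl]pent-1-en-1-yl}-4,5-dimethoxyphenol
Conditions: K2CO3 (cat.), MeOH, 0 °C; no contact with acidic silica
Reagents that add atoms: none
Why: Base-catalysed methanolysis of the aryl acetate frees the phenol in a basic medium, which avoids the acid-induced dehydrative closure through an ortho-quinone methide that would erase the carbinol configuration.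

**Step 15**
Reactants: 22 2-{(1Z,3S)-3-hydroxy-3-methyl-5-[(1S,2R)-1,2,3-trimethylcyclohex-3-en-1-yl]pent-1-en-1-yl}-4,5-dimethoxyphenol
Product: 23 (2S)-8,9-dimethoxy-2-methyl-2-{2-[(1S,2R)-1,2,3-trimethylcyclohex-3-en-1-yl]ethyl}-1-oxaspiro[4.5]deca-3,7,9-trien-6-one (both epimers at the spiro carbon C5)
Conditions: PhI(OAc)2 (1.05 equiv), NaHCO3, (CF3)2CHOH–CH2Cl2, −20 °C
Reagents that add atoms: none
Why: Oxidative dearomatisation with trivalent iodine (spiroetherification): the oxidised phenol is captured by 5-exo-trig attack of the pre-organised tertiary hydroxyl group on the alkenyl-bearing ortho carbon, which lies para to a methoxy group, so the aryl C–O bond is made without touching the carbinol C–O bond, and the new spiro centre need not be controlled because step 16 erases it.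

**Step 16**
Reactants: 23 (2S)-8,9-dimethoxy-2-methyl-2-{2-[(1S,2R)-1,2,3-trimethylcyclohex-3-en-1-yl]ethyl}-1-oxaspiro[4.5]deca-3,7,9-trien-6-one
Product: 24 (2S)-5,6-dimethoxy-2-methyl-2-{2-[(1S,2R)-1,2,3-trimethylcyclohex-3-en-1-yl]ethyl}-2H-chromen-8-ol
Conditions: BF3·OEt2 (20 mol %), CH2Cl2, −78 °C → −20 °C; aq. NaHCO3
Reagents that add atoms: none
Why: Dienone–phenol rearrangement run as a ring expansion: BF3 binds the carbonyl oxygen at C6 of 23 (a vinylogous ester and by far the most basic site) and turns the six-membered carbocycle into a pentadienyl cation whose only hydrogen-bearing terminus, C10 (future C4a), adjoins the spiro carbon C5 (future C8a). The vinylic carbon C4 then moves from C5 to C10 in a suprafacial 1,2-shift, which can be drawn as 3-exo-trig attack of the C3=C4 π bond on C10 to a cyclopropylcarbinyl-type bridge followed by cleavage of the old C4–C5 bond, so that the five-membered ring O1–C2–C3=C4–C5 takes up C10 and becomes the six-membered 2H-pyran. The shift is pushed by the lone pair of O1, the resulting cation is stabilised by O1 and by the 9-methoxy group, and loss of the proton from C10 rearomatises the carbocycle, makes the step irreversible and hands the acid on to the next molecule. The closest known reaction type is the acid-induced ring enlargement of spirocyclohexadienones, among them oxaspiro dienones that give benzo-fused cyclic ethers. No stereocentre is created: the spiro centre is erased, so both epimers of 23 converge, and C2 keeps its (S) configuration because none of its four bonds takes part. The step needs carbon instead of oxygen migration (a carbon shift leaves an oxocarbenium ion, an oxygen shift would need a strained oxiranium ion and leave only an allyl cation), migration to C10 and not to the carbonyl carbon C6 (only the former can end in an arene), and survival of the tertiary allylic C2–O1 bond (catalytic Lewis acid, low temperature, ether oxygen far less basic than the carbonyl oxygen).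

**Step 17**
Reactants: 24 (2S)-5,6-dimethoxy-2-methyl-2-{2-[(1S,2R)-1,2,3-trimethylcyclohex-3-en-1-yl]ethyl}-2H-chromen-8-ol
Product: 26 (2S)-6-methoxy-2-methyl-2-{2-[(1S,2R)-1,2,3-trimethylcyclohex-3-en-1-yl]ethyl}-2H-chromene-5,8-dione, via quinone hemiketal 25 (not isolated)
Conditions: PhI(OAc)2 (1.1 equiv), MeCN–H2O, 0 °C, exclusion of light
Reagents that add atoms: water O
Why: Oxidative demethylation of a para-methoxyphenol with trivalent iodine: water adds at the methoxy-bearing carbon para to the hydroxyl group and methanol is lost, which gives only the 5,8-quinone and leaves the 6-methoxy group, both alkenes and all stereocentres untouched.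

**Compound list**
1 | geranyl propionate, (2E)-3,7-dimethylocta-2,6-dien-1-yl propanoate | CCC(=O)OC/C=C(\C)CCC=C(C)C | starting material
2 | boron ketene acetal of 1 (methyl cis to O–B, (4R,5R)-diazaborolidine) | C/C=C(/OC/C=C(\C)CCC=C(C)C)OB1N(S(=O)(=O)c2cc(cc(c2)C(F)(F)F)C(F)(F)F)[C@H](c2ccccc2)[C@@H](c2ccccc2)N1S(=O)(=O)c2cc(cc(c2)C(F)(F)F)C(F)(F)F | intermediate
3 | (2R,3S)-3-ethenyl-2,3,7-trimethyloct-6-enoic acid | C=C[C@]([C@@H](C)C(=O)O)(C)CCC=C(C)C | intermediate
4 | (3R,4S)-4-ethenyl-3,4,8-trimethylnon-7-en-2-one | C=C[C@]([C@@H](C)C(C)=O)(C)CCC=C(C)C | intermediate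
5 | secondary ozonide of 4 (1,2,4-trioxolane at the former trisubstituted alkene) | C=C[C@]([C@@H](C)C(C)=O)(C)CCC1OOC(C)(C)O1 | intermediate
6 | (4S,5R)-4-ethenyl-4,5-dimethyl-6-oxoheptanal | C=C[C@]([C@@H](C)C(C)=O)(C)CCC=O | intermediate
7 | (5S,6S)-5-ethenyl-1,5,6-trimethylcyclohex-1-ene | C=C[C@]1(C)CCC=C(C)[C@@H]1C | intermediate
8 | but-2-yn-1-ol | CC#CCO | starting material
9 | sodium cyclic alkenylalanate from 8 | [Na+].CC1=CCO[Al-]1(OCCOC)OCCOC | intermediate
10 | (2Z)-3-iodobut-2-en-1-ol | OC/C=C(/C)I | intermediate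
11 | B-alkyl-9-borabicyclo[3.3.1]nonane from 7 | B1(CC[C@]2(C)CCC=C(C)[C@@H]2C)C3CCCC1CCC3 | intermediate
12 | (2Z)-3-methyl-5-[(1S,2R)-1,2,3-trimethylcyclohex-3-en-1-yl]pent-2-en-1-ol | OC/C=C(/C)CC[C@]1(C)CCC=C(C)[C@@H]1C | intermediate
13 | [(2R,3S)-3-methyl-3-{2-[(1S,2R)-1,2,3-trimethylcyclohex-3-en-1-yl]ethyl}oxiran-2-yl]methanol | OC[C@H]1O[C@@]1(C)CC[C@]2(C)CCC=C(C)[C@@H]2C | intermediate
14 | (2S,3S)-3-(chloromethyl)-2-methyl-2-{2-[(1S,2R)-1,2,3-trimethylcyclohex-3-en-1-yl]ethyl}oxirane | ClC[C@H]1O[C@@]1(C)CC[C@]2(C)CCC=C(C)[C@@H]2C | intermediate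
15 | dilithium alkoxide acetylide of 16 | [Li]C#C[C@](C)(CC[C@]1(C)CCC=C(C)[C@@H]1C)O[Li] | intermediate
16 | (3S)-3-methyl-5-[(1S,2R)-1,2,3-trimethylcyclohex-3-en-1-yl]pent-1-yn-3-ol | C#C[C@](C)(CC[C@]1(C)CCC=C(C)[C@@H]1C)O | intermediate
17 | 3,4-dimethoxyphenol | COc1ccc(O)cc1OC | starting material
18 | 2-iodo-4,5-dimethoxyphenol | Oc1cc(OC)c(OC)cc1I | intermediate
19 | 2-iodo-4,5-dimethoxyphenyl acetate | CC(=O)Oc1cc(OC)c(OC)cc1I | intermediate
20 | 2-{(3S)-3-hydroxy-3-methyl-5-[(1S,2R)-1,2,3-trimethylcyclohex-3-en-1-yl]pent-1-yn-1-yl}-4,5-dimethoxyphenyl acetate | CC(=O)Oc1cc(OC)c(OC)cc1C#C[C@](C)(CC[C@]2(C)CCC=C(C)[C@@H]2C)O | intermediate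
21 | 2-{(1Z,3S)-3-hydroxy-3-methyl-5-[(1S,2R)-1,2,3-trimethylcyclohex-3-en-1-yl]pent-1-en-1-yl}-4,5-dimethoxyphenyl acetate | CC(=O)Oc1cc(OC)c(OC)cc1/C=C\[C@](C)(CC[C@]2(C)CCC=C(C)[C@@H]2C)O | intermediate
22 | 2-{(1Z,3S)-3-hydroxy-3-methyl-5-[(1S,2R)-1,2,3-trimethylcyclohex-3-en-1-yl]pent-1-en-1-yl}-4,5-dimethoxyphenol | Oc1cc(OC)c(OC)cc1/C=C\[C@](C)(CC[C@]2(C)CCC=C(C)[C@@H]2C)O | intermediate
23 | (2S)-8,9-dimethoxy-2-methyl-2-{2-[(1S,2R)-1,2,3-trimethylcyclohex-3-en-1-yl]ethyl}-1-oxaspiro[4.5]deca-3,7,9-trien-6-one, both epimers at C5 | COC1=CC(=O)C2(C=C1OC)C=C[C@](C)(CC[C@]3(C)CCC=C(C)[C@@H]3C)O2 | intermediate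
24 | (2S)-5,6-dimethoxy-2-methyl-2-{2-[(1S,2R)-1,2,3-trimethylcyclohex-3-en-1-yl]ethyl}-2H-chromen-8-ol | COc1cc(O)c2c(c1OC)C=C[C@](C)(CC[C@]3(C)CCC=C(C)[C@@H]3C)O2 | intermediate
25 | (2S)-5-hydroxy-5,6-dimethoxy-2-methyl-2-{2-[(1S,2R)-1,2,3-trimethylcyclohex-3-en-1-yl]ethyl}-2H-chromen-8(5H)-one (quinone hemiketal) | COC1=CC(=O)C2=C(C=C[C@](C)(CC[C@]3(C)CCC=C(C)[C@@H]3C)O2)C1(O)OC | intermediate
26 | (2S)-6-methoxy-2-methyl-2-{2-[(1S,2R)-1,2,3-trimethylcyclohex-3-en-1-yl]ethyl}-2H-chromene-5,8-dione | COC1=CC(=O)C2=C(C=C[C@](C)(CC[C@]3(C)CCC=C(C)[C@@H]3C)O2)C1=O | target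

**Step count**
- Total step count: 17.
- Longest linear sequence: 14 (steps 1–4, 6–9, 12–17).

**Steps most likely to fail**

Step 16.
- Risk: ionisation of the tertiary, doubly allylic C2–O1 bond (loss of configuration or elimination) or migration of oxygen may outrun the carbon shift.
- Fallback: it sets out from 22 and returns at 26, and it takes the styrenyl double bond out of play before the ring expansion.
- Diimide (2-nitrobenzenesulfonyl hydrazide, Et3N) should reduce the cis-disubstituted alkene of 22 selectively to the saturated phenol carbinol F1.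
- PhI(OAc)2 with NaHCO3 should then close the spiro-tetrahydrofuran dienone F2, whose C2–O bond is no longer allylic.
- The acid-induced 1,2-alkyl shift, the dienone–phenol ring expansion of an oxaspiro dienone to a chroman, should give the chroman-8-ol F3.
- PhI(OAc)2 in aqueous MeCN should give the chroman-5,8-dione F4.
- Dehydrogenation with DDQ in hot dioxane, the known way from dihydropyrano-quinones to pyrano-quinones, installs C3=C4 and leads to 26.

Step 15.
- Risk: capture of the oxidised phenol at the methoxy-bearing para carbon by acetate or adventitious water, or a semipinacol shift of the carbinol, may compete with attack at the alkenyl-bearing carbon.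
- Fallback: it sets out from 22 and returns at 24, and it takes the para pathway on purpose and corrects it afterwards.
- PhI(OAc)2 in MeOH should give the quinone monoketal F5.
- Catalytic BF3·OEt2 in CH2Cl2–(CF3)2CHOH ionises the ketal in the known manner of acid-activated quinone monoketals.
- The tethered carbinol captures the cation at the carbon ortho to the carbonyl oxygen to form 23 in the flask, and the same acid expands it to 24.

Step 1.
- Risk: slow rearrangement at the fully substituted allyl terminus, incomplete control of enolate geometry, or poor facial selectivity.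
- Fallback: it sets out from 1 and returns at 3, and it separates relative from absolute control.
- LDA in THF–DMPU and Me3SiCl should give the (Z)-silyl ketene acetal F6.
- On warming, F6 should pass through the same chair (Ireland–Claisen rearrangement) to the racemic trimethylsilyl ester F7.
- Hydrolysis on work-up should give the racemic acid F8.
- Fractional crystallisation of the (S)-1-phenylethylammonium salt F9, or of the salt of the antipodal amine if that one crystallises better, followed by acidification should give 3.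

**Further compounds**
F1 | step 16 | saturated phenol carbinol | Oc1cc(OC)c(OC)cc1CC[C@](C)(CC[C@]2(C)CCC=C(C)[C@@H]2C)O
F2 | step 16 | spiro-tetrahydrofuran dienone | COC1=CC(=O)C2(C=C1OC)CC[C@](C)(CC[C@]3(C)CCC=C(C)[C@@H]3C)O2
F3 | step 16 | chroman-8-ol | COc1cc(O)c2c(c1OC)CC[C@](C)(CC[C@]3(C)CCC=C(C)[C@@H]3C)O2
F4 | step 16 | chroman-5,8-dione | COC1=CC(=O)C2=C(CC[C@](C)(CC[C@]3(C)CCC=C(C)[C@@H]3C)O2)C1=O
F5 | step 15 | quinone monoketal | COC1=CC(=O)C(/C=C\[C@](C)(CC[C@]2(C)CCC=C(C)[C@@H]2C)O)=CC1(OC)OC
F6 | step 1 | (Z)-silyl ketene acetal | C/C=C(/OC/C=C(\C)CCC=C(C)C)O[Si](C)(C)C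
F7 | step 1 | racemic trimethylsilyl ester | C=C[C@]([C@@H](C)C(=O)O[Si](C)(C)C)(C)CCC=C(C)C.C=C[C@@]([C@H](C)C(=O)O[Si](C)(C)C)(C)CCC=C(C)C
F8 | step 1 | racemic acid | C=C[C@]([C@@H](C)C(=O)O)(C)CCC=C(C)C.C=C[C@@]([C@H](C)C(=O)O)(C)CCC=C(C)C
F9 | step 1 | (S)-1-phenylethylammonium salt | C=C[C@]([C@@H](C)C(=O)[O-])(C)CCC=C(C)C.C[C@H]([NH3+])c1ccccc1
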